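**Retrosynthetic overview**
1. Ring C is closed last. The O1–C2 bond forms by a catalytic asymmetric oxa-Michael reaction of the free 2'-hydroxychalcone, which sets 2S. Rings A and B come from anisole and resorcinol, so the pyranone is the only ring that is built.
2. The C4–C4a bond forms from an A-ring aryllithium (Br/Li exchange) and a B-ring Weinreb cinnamamide. The cinnamamide comes from resorcinol by silylation, bromination and a Heck reaction.
3. The key step makes the side-chain CH–CMe2(OH) bond. It is a proton-triggered, stereoretentive 1,2-shift from boron to carbon in an isopropenyl boronate, followed by C–B oxidation.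
4. Two earlier 1,2-shifts on boron give the benzylic carbon (ArLi + ClCH2Bpin) and the side-chain stereocentre ((+)-sparteine lithiation–borylation with a homoprenyl carbamate).
5. The A-ring pattern comes from anisole by double meta C–H borylation/oxidation, bis-TIPS protection, and dibromination at both positions next to OMe.

Assumption: the SMILES is read as (2S) at C-2 and (S) at the side-chain methine, and the route is written for the thiourea pseudoenantiomer that gives the 2S sense.

**Step 1**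
Reactants: 1 anisole
Product: 3 5-methoxyresorcinol (5-methoxybenzene-1,3-diol), via 3,5-bis(pinacolboryl)anisole 2 (not isolated)
Conditions: [Ir(OMe)(cod)]2 (1.5 mol %), dtbpy (3 mol %), B2pin2 (2.2 equiv), THF, 80 °C; then 30 % H2O2, aq NaOH, 0 °C; HCl work-up
Reagents that add atoms: bis(pinacolato)diboron CC1(C)OB(OC1(C)C)B1OC(C)(C)C(C)(C)O1 (boron, in 2 only); hydrogen peroxide OO
Why: Sterically governed Ir-catalysed C–H borylation places boron at both positions meta to OMe, the para-monoboryl by-product cannot react further and is removed as 4-methoxyphenol, and boronate oxidation gives the diol (C–H borylation/oxidation).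

**Step 2**
Reactants: 3 5-methoxyresorcinol
Product: 4 3,5-bis(triisopropylsilyloxy)anisole
Conditions: TIPSCl (2.3 equiv), imidazole, DMF, rt
Reagents that add atoms: triisopropylsilyl chloride CC(C)[Si](Cl)(C(C)C)C(C)C
Why: Standard phenol silylation, which gives groups that survive organolithiums and shield the C–H lying between them.

**Step 3**
Reactants: 4 3,5-bis(triisopropylsilyloxy)anisole
Product: 5 2,4-dibromo-3-methoxy-1,5-bis(triisopropylsilyloxy)benzene
Conditions: NBS (2.05 equiv), CH2Cl2, −20 → 0 °C, dark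
Reagents that add atoms: N-bromosuccinimide O=C1CCC(=O)N1Br
Why: In this electrophilic aromatic bromination all three C–H sites are activated, but the one between two OTIPS groups is buried, so both bromines enter next to the small OMe group.

**Step 4**
Reactants: 6 4-methylpent-3-en-1-ol
Product: 7 4-methylpent-3-enyl N,N-diisopropylcarbamate
Conditions: iPr2NCOCl, Et3N, CH2Cl2, reflux
Reagents that add atoms: N,N-diisopropylcarbamoyl chloride CC(C)N(C(C)C)C(=O)Cl
Why: O-Carbamoylation installs the Hoppe directing and leaving group needed for the chiral carbenoid.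

**Step 5**
Reactants: 5 2,4-dibromo-3-methoxy-1,5-bis(triisopropylsilyloxy)benzene; 7 4-methylpent-3-enyl N,N-diisopropylcarbamate
Product: 13 2-[(2S)-1-[3-bromo-2-methoxy-4,6-bis(triisopropylsilyloxy)phenyl]-5-methylhex-4-en-2-yl]-4,4,5,5-tetramethyl-1,3,2-dioxaborolane, via aryllithium 8 (not isolated), via chloromethyl boronate complex 9 (not isolated), via benzylboronic ester 10 (not isolated), via (R)-lithiated carbamate 11 (not isolated), via benzyl boronate complex 12 (not isolated)
Conditions: flask A: 5, n-BuLi (1.0 equiv), Et2O, −78 °C; ClCH2Bpin, −78 °C → rt. Flask B: 7 (1.4 equiv), s-BuLi (1.3 equiv), (+)-sparteine (1.4 equiv), Et2O, −78 °C, 5 h. A into B, −78 °C; MgBr2·OEt2, → reflux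
Reagents that add atoms: 2-(chloromethyl)-4,4,5,5-tetramethyl-1,3,2-dioxaborolane ClCB1OC(C)(C)C(C)(C)O1; n-butyllithium [Li]CCCC (lithium in 8 and 9 only); sec-butyllithium [Li]C(C)CC (lithium in 11 and 12 only)
Why: A single Br/Li exchange and a Matteson-type 1,2-aryl shift give 10, and lithiation–borylation then sets the (S) centre, because (+)-sparteine/s-BuLi removes the pro-R proton, borylation proceeds with retention, and the benzyl group migrates anti to the carbamate with inversion.

**Step 6**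
Reactants: 13 (S)-secondary boronic ester; 14 2-bromopropene
Product: 18 (3S)-3-{[3-bromo-2-methoxy-4,6-bis(triisopropylsilyloxy)phenyl]methyl}-2,6-dimethylhept-5-en-2-ol, via isopropenyllithium 15 (not isolated), via isopropenyl boronate complex 16 (not isolated), via tertiary boronic ester 17 (not isolated)
Conditions: 14 (1.3 equiv), t-BuLi (2.4 equiv), Et2O, −78 °C; 13, THF, −78 °C; 2,6-di-tert-butylpyridinium triflate (1.3 equiv), CH2Cl2, −78 → 0 °C; NaBO3·4H2O, THF/H2O, rt
Reagents that add atoms: sodium perborate [Na+].[Na+].O[B-]1(O)OO[B-](O)(O)OO1 (oxygen); tert-butyllithium [Li]C(C)(C)C (lithium in 15 and 16 only)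
Why: Proposed new method: a Brønsted-acid-triggered 1,2-metallate shift of an alkenyl pinacol boronate, in which the anionic boron makes the isopropenyl C=C strongly nucleophilic at CH2, a hindered pyridinium acid (too weak to attack the prenyl alkene or the silyl ethers, and with a conjugate base that cannot bind boron) protonates it in the Markovnikov sense, and the developing tertiary cation is captured in concert by the antiperiplanar B–C(sec-alkyl) bond, which migrates with retention to form the hindered CH–CMe2 bond as 17 before perborate oxidation to the carbinol; the closest known reaction types are the Zweifel olefination, other electrophile-induced 1,2-shifts of vinyl boronate complexes, and protonation-induced migrations of alkenyl- and alkynyl-trialkylborates.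

**Step 7**
Reactants: 19 resorcinol
Product: 20 1,3-bis(triisopropylsilyloxy)benzene
Conditions: TIPSCl (2.3 equiv), imidazole, DMF, rt
Reagents that add atoms: triisopropylsilyl chloride CC(C)[Si](Cl)(C(C)C)C(C)C
Why: Standard phenol silylation, using the same protecting group as on ring A so that one final fluoride step removes all four.

**Step 8**
Reactants: 20 1,3-bis(triisopropylsilyloxy)benzene
Product: 21 1-bromo-2,4-bis(triisopropylsilyloxy)benzene
Conditions: NBS (1.0 equiv), MeCN, 0 °C
Reagents that add atoms: N-bromosuccinimide O=C1CCC(=O)N1Br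
Why: Electrophilic bromination goes to C-4 (ortho/para to the two oxygens), because C-2 is blocked by both silyl groups.

**Step 9**
Reactants: 21 1-bromo-2,4-bis(triisopropylsilyloxy)benzene; 22 N-methoxy-N-methylacrylamide
Product: 23 (E)-3-[2,4-bis(triisopropylsilyloxy)phenyl]-N-methoxy-N-methylprop-2-enamide
Conditions: Pd2(dba)3 (1.5 mol %), [HP(t-Bu)3]BF4 (6 mol %), Cy2NMe, dioxane, 80 °C
Reagents that add atoms: none
Why: This is a Mizoroki–Heck reaction in which the bulky electron-rich phosphine handles the electron-rich ortho-substituted bromide, and syn-insertion/syn-β-hydride elimination gives the E-alkene.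

**Step 10**
Reactants: 18 (3S)-bromoaryl carbinol; 23 (E)-Weinreb cinnamamide
Product: 26 (E)-1-{3-[(2S)-2-(2-hydroxypropan-2-yl)-5-methylhex-4-enyl]-2-methoxy-4,6-bis(triisopropylsilyloxy)phenyl}-3-[2,4-bis(triisopropylsilyloxy)phenyl]prop-2-en-1-one, via dilithiated arene 24 (not isolated), via tetrahedral adduct 25 (not isolated)
Conditions: 18, n-BuLi (2.1 equiv), THF, −78 °C; 23 (1.1 equiv), −78 → −20 °C; AcOH quench
Reagents that add atoms: n-butyllithium [Li]CCCC (lithium in 24 and 25 only)
Why: Alkoxide formation and Br/Li exchange are followed by a Weinreb ketone synthesis, whose chelated 1,2-adduct prevents over-addition and conjugate addition and gives the chalcone without enolate chemistry or any effect on the stereocentre.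

**Step 11**
Reactants: 26 tetra-TIPS chalcone
Product: 27 (E)-1-{4,6-dihydroxy-3-[(2S)-2-(2-hydroxypropan-2-yl)-5-methylhex-4-enyl]-2-methoxyphenyl}-3-(2,4-dihydroxyphenyl)prop-2-en-1-one
Conditions: TBAF/AcOH (1:1.2, 5 equiv), THF, 0 °C, dark
Reagents that add atoms: none
Why: Fluoride desilylation buffered with acetic acid keeps every phenol protonated, so the chalcone is released without uncatalysed racemic ring closure and without acid damage to the carbinol or the prenyl group.

**Step 12**
Reactants: 27 free chalcone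
Product: 28 (2S)-2-(2,4-dihydroxyphenyl)-7-hydroxy-6-[(2S)-2-(2-hydroxypropan-2-yl)-5-methylhex-4-enyl]-5-methoxychroman-4-one (target)
Conditions: 9-amino(9-deoxy)-epi-quinine or -epi-quinidine 3,5-bis(trifluoromethyl)phenyl thiourea (20 mol %, the pseudoenantiomer that furnishes 2S), toluene/2-MeTHF 4:1, 0 °C → rt, dark; chromatography
Reagents that add atoms: none
Why: In this organocatalytic asymmetric intramolecular oxa-Michael addition (biomimetic chalcone–flavanone isomerisation) the quinuclidine activates the 2'-OH while the thiourea binds the enone carbonyl, so the catalyst sets C-2 as S independently of the remote side-chain centre, and the minor 2R product is a separable diastereomer.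

**Compound list**
1 | anisole | COc1ccccc1 | starting material
2 | 3,5-bis(pinacolboryl)anisole | COc1cc(B2OC(C)(C)C(C)(C)O2)cc(B2OC(C)(C)C(C)(C)O2)c1 | intermediate (not isolated)
3 | 5-methoxyresorcinol | COc1cc(O)cc(O)c1 | intermediate
4 | 3,5-bis(triisopropylsilyloxy)anisole | COc1cc(O[Si](C(C)C)(C(C)C)C(C)C)cc(O[Si](C(C)C)(C(C)C)C(C)C)c1 | intermediate
5 | 2,4-dibromo-3-methoxy-1,5-bis(triisopropylsilyloxy)benzene | COc1c(Br)c(O[Si](C(C)C)(C(C)C)C(C)C)cc(O[Si](C(C)C)(C(C)C)C(C)C)c1Br | intermediate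
6 | 4-methylpent-3-en-1-ol | CC(C)=CCCO | starting material
7 | 4-methylpent-3-enyl N,N-diisopropylcarbamate | CC(C)=CCCOC(=O)N(C(C)C)C(C)C | intermediate
8 | 3-bromo-2-methoxy-4,6-bis(triisopropylsilyloxy)phenyllithium | COc1c([Li])c(O[Si](C(C)C)(C(C)C)C(C)C)cc(O[Si](C(C)C)(C(C)C)C(C)C)c1Br | intermediate (not isolated)
9 | lithium aryl(chloromethyl)pinacolboronate | [Li+].COc1c([B-]2(CCl)OC(C)(C)C(C)(C)O2)c(O[Si](C(C)C)(C(C)C)C(C)C)cc(O[Si](C(C)C)(C(C)C)C(C)C)c1Br | intermediate (not isolated)
10 | 2-[3-bromo-2-methoxy-4,6-bis(triisopropylsilyloxy)benzyl]-4,4,5,5-tetramethyl-1,3,2-dioxaborolane | COc1c(CB2OC(C)(C)C(C)(C)O2)c(O[Si](C(C)C)(C(C)C)C(C)C)cc(O[Si](C(C)C)(C(C)C)C(C)C)c1Br | intermediate (not isolated)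
11 | (R)-1-lithio-4-methylpent-3-enyl N,N-diisopropylcarbamate, (+)-sparteine complex | [Li][C@H](CC=C(C)C)OC(=O)N(C(C)C)C(C)C | intermediate (not isolated)
12 | lithium benzyl[(R)-1-carbamoyloxy-4-methylpent-3-enyl]pinacolboronate | [Li+].COc1c(C[B-]2(OC(C)(C)C(C)(C)O2)[C@H](CC=C(C)C)OC(=O)N(C(C)C)C(C)C)c(O[Si](C(C)C)(C(C)C)C(C)C)cc(O[Si](C(C)C)(C(C)C)C(C)C)c1Br | intermediate (not isolated)
13 | (S)-secondary boronic ester ArCH2-CH(Bpin)-CH2CH=CMe2 | COc1c(C[C@H](CC=C(C)C)B2OC(C)(C)C(C)(C)O2)c(O[Si](C(C)C)(C(C)C)C(C)C)cc(O[Si](C(C)C)(C(C)C)C(C)C)c1Br | intermediate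
14 | 2-bromopropene | C=C(C)Br | starting material
15 | isopropenyllithium | [Li]C(C)=C | intermediate (not isolated)
16 | lithium (S)-sec-alkyl(isopropenyl)pinacolboronate | [Li+].COc1c(C[C@H](CC=C(C)C)[B-]2(C(C)=C)OC(C)(C)C(C)(C)O2)c(O[Si](C(C)C)(C(C)C)C(C)C)cc(O[Si](C(C)C)(C(C)C)C(C)C)c1Br | intermediate (not isolated)
17 | (S)-tertiary boronic ester ArCH2-CH(prenyl)-CMe2-Bpin | COc1c(C[C@H](CC=C(C)C)C(C)(C)B2OC(C)(C)C(C)(C)O2)c(O[Si](C(C)C)(C(C)C)C(C)C)cc(O[Si](C(C)C)(C(C)C)C(C)C)c1Br | intermediate (not isolated)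
18 | (3S)-3-{[3-bromo-2-methoxy-4,6-bis(triisopropylsilyloxy)phenyl]methyl}-2,6-dimethylhept-5-en-2-ol | COc1c(C[C@H](CC=C(C)C)C(C)(C)O)c(O[Si](C(C)C)(C(C)C)C(C)C)cc(O[Si](C(C)C)(C(C)C)C(C)C)c1Br | intermediate
19 | resorcinol | Oc1cccc(O)c1 | starting material
20 | 1,3-bis(triisopropylsilyloxy)benzene | CC(C)[Si](C(C)C)(C(C)C)Oc1cccc(O[Si](C(C)C)(C(C)C)C(C)C)c1 | intermediate
21 | 1-bromo-2,4-bis(triisopropylsilyloxy)benzene | Brc1ccc(O[Si](C(C)C)(C(C)C)C(C)C)cc1O[Si](C(C)C)(C(C)C)C(C)C | intermediate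
22 | N-methoxy-N-methylacrylamide | C=CC(=O)N(C)OC | starting material
23 | (E)-3-[2,4-bis(triisopropylsilyloxy)phenyl]-N-methoxy-N-methylprop-2-enamide | CON(C)C(=O)/C=C/c1ccc(O[Si](C(C)C)(C(C)C)C(C)C)cc1O[Si](C(C)C)(C(C)C)C(C)C | intermediate
24 | dilithiated arene (aryllithium, lithium alkoxide) | COc1c(C[C@H](CC=C(C)C)C(C)(C)O[Li])c(O[Si](C(C)C)(C(C)C)C(C)C)cc(O[Si](C(C)C)(C(C)C)C(C)C)c1[Li] | intermediate (not isolated)
25 | tetrahedral Weinreb adduct (dilithium salt) | COc1c(C[C@H](CC=C(C)C)C(C)(C)O[Li])c(O[Si](C(C)C)(C(C)C)C(C)C)cc(O[Si](C(C)C)(C(C)C)C(C)C)c1C(O[Li])(N(C)OC)/C=C/c1ccc(O[Si](C(C)C)(C(C)C)C(C)C)cc1O[Si](C(C)C)(C(C)C)C(C)C | intermediate (not isolated)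
26 | tetra-TIPS (E)-chalcone | COc1c(C[C@H](CC=C(C)C)C(C)(C)O)c(O[Si](C(C)C)(C(C)C)C(C)C)cc(O[Si](C(C)C)(C(C)C)C(C)C)c1C(=O)/C=C/c1ccc(O[Si](C(C)C)(C(C)C)C(C)C)cc1O[Si](C(C)C)(C(C)C)C(C)C | intermediate
27 | free (E)-chalcone | COc1c(C[C@H](CC=C(C)C)C(C)(C)O)c(O)cc(O)c1C(=O)/C=C/c1ccc(O)cc1O | intermediate
28 | (2S)-2-(2,4-dihydroxyphenyl)-7-hydroxy-6-[(2S)-2-(2-hydroxypropan-2-yl)-5-methylhex-4-enyl]-5-methoxychroman-4-one | COc1c(C[C@H](CC=C(C)C)C(C)(C)O)c(O)cc2c1C(=O)C[C@@H](c1ccc(O)cc1O)O2 | target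

**Totals**
- Total steps: 12.
- Longest linear sequence: 8 (steps 1, 2, 3, 5, 6, 10, 11, 12).

**Three steps most likely to fail**

**Step 6 (the proposed new step).**
- Risk: the acid may protonate a pinacolate oxygen, giving a borinic ester, or the ipso carbon, giving back 13 and propene, instead of the terminal CH2.
- Fallback (known chemistry): it sets out from 13 and comes back at 18. Addition of 15 gives 16 as in the route. Iodine (THF, −78 °C) then triggers the 1,2-shift to the β-iodo tertiary boronic ester F6. NaOMe/MeOH causes anti-elimination to the (S)-lavandulyl arene F7 (Zweifel olefination, with retention). A Mukaiyama hydration (Co(acac)2 cat., PhSiH3, O2, THF, rt) then hydrates the 1,1-disubstituted alkene faster than the trisubstituted prenyl alkene and gives 18.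

**Step 12.**
- Risk: the four free phenols may occupy the catalyst and lower the rate and the facial selectivity.
- Fallback: it sets out from 27 and comes back at 28. NaOAc in EtOH at 60 °C closes the ring without control to a roughly 1:1 mixture of 28 and the (2R)-epimer F8. A kinetic resolution by asymmetric transfer hydrogenation ([Cp*RhCl((R,R)-TsDPEN)], HCO2H/Et3N, EtOAc, rt) reduces only F8 to the cis-(2R,4R)-flavan-4-ol F9. Unchanged 28 is then separated by chromatography.

**Step 3.**
- Risk: the para-directing OMe group could steer some bromine to the site between the two OTIPS groups.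
- Fallback: it sets out from resorcinol 19 and comes back at 5. The bromine positions are fixed before the methoxy oxygen is introduced.
  - Br2 (2 equiv, AcOH, 0 °C) gives 4,6-dibromoresorcinol F1.
  - TIPSCl/imidazole gives 1,5-dibromo-2,4-bis(triisopropylsilyloxy)benzene F2.
  - LDA (THF, −78 °C) removes the acidic proton between the two bromines to give 2,6-dibromo-3,5-bis(triisopropylsilyloxy)phenyllithium F3.
  - B(OMe)3 gives the lithium aryltrimethoxyborate F4.
  - H2O2/AcOH gives 2,6-dibromo-3,5-bis(triisopropylsilyloxy)phenol F5.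
  - MeI/K2CO3 in acetone gives 5.

**Further compounds**
F1 | step 3 | 4,6-dibromobenzene-1,3-diol | Oc1cc(O)c(Br)cc1Br
F2 | step 3 | 1,5-dibromo-2,4-bis(triisopropylsilyloxy)benzene | Brc1cc(Br)c(O[Si](C(C)C)(C(C)C)C(C)C)cc1O[Si](C(C)C)(C(C)C)C(C)C
F3 | step 3 | 2,6-dibromo-3,5-bis(triisopropylsilyloxy)phenyllithium | [Li]c1c(Br)c(O[Si](C(C)C)(C(C)C)C(C)C)cc(O[Si](C(C)C)(C(C)C)C(C)C)c1Br
F4 | step 3 | lithium [2,6-dibromo-3,5-bis(triisopropylsilyloxy)phenyl]trimethoxyborate | [Li+].CO[B-](OC)(OC)c1c(Br)c(O[Si](C(C)C)(C(C)C)C(C)C)cc(O[Si](C(C)C)(C(C)C)C(C)C)c1Br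
F5 | step 3 | 2,6-dibromo-3,5-bis(triisopropylsilyloxy)phenol | Oc1c(Br)c(O[Si](C(C)C)(C(C)C)C(C)C)cc(O[Si](C(C)C)(C(C)C)C(C)C)c1Br
F6 | step 6 | β-iodo tertiary boronic ester ArCH2-CH(prenyl)-C(Me)(CH2I)-Bpin | COc1c(C[C@H](CC=C(C)C)C(C)(CI)B2OC(C)(C)C(C)(C)O2)c(O[Si](C(C)C)(C(C)C)C(C)C)cc(O[Si](C(C)C)(C(C)C)C(C)C)c1Br
F7 | step 6 | 2-bromo-3-methoxy-4-[(2S)-5-methyl-2-(prop-1-en-2-yl)hex-4-enyl]-1,5-bis(triisopropylsilyloxy)benzene | COc1c(C[C@H](CC=C(C)C)C(C)=C)c(O[Si](C(C)C)(C(C)C)C(C)C)cc(O[Si](C(C)C)(C(C)C)C(C)C)c1Br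
F8 | step 12 | (2R)-epimer of the target | COc1c(C[C@H](CC=C(C)C)C(C)(C)O)c(O)cc2c1C(=O)C[C@H](c1ccc(O)cc1O)O2
F9 | step 12 | cis-(2R,4R)-flavan-4-ol from the (2R)-epimer | COc1c(C[C@H](CC=C(C)C)C(C)(C)O)c(O)cc2c1[C@H](O)C[C@H](c1ccc(O)cc1O)O2
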